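**Assumptions (one line):** 2-Iodo-4-methoxyphenol (1) and (2E,6E)-farnesyl bromide (2) are commercial. The quinine- or quinidine-derived amine that gives the (1R,6S)-epoxide 8 must be confirmed by screening the pair.

## Retrosynthetic overview
1. The target (1R,5R,6R) is a cis-epoxy alcohol, made by chemoselective Luche reduction of the C5 ketone of epoxyquinone 9. Hydride arrives anti to the epoxide, so the OH ends up cis to it.
2. Epoxyquinone 9 comes from hydrolysis of epoxy ketal 8. Ketal 8 comes from one catalytic enantioselective Weitz–Scheffer epoxidation of the prochiral quinone monoketal 7, which sets both epoxide stereocentres. Only the farnesyl-bearing enone reacts: the ketal blocks one carbonyl, and the other alkene is a β,β-disubstituted enone.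
3. Monoketal 7 comes from Cu-catalysed ethyl conjugate addition to the unsubstituted enone of monoketal 5, then Saegusa oxidation.
4. Monoketal 5 comes from PIDA/MeOH dearomatisation of 2-farnesyl-4-methoxyphenol 4, which comes from Stille coupling of iodophenol 1 with farnesylstannane 3.
5. Ring order: the carbocycle is never built. The arene is dearomatised to the cyclohexadienone, and the oxirane is formed last.

## Route

**Step 1**
Reactants: 2 (2E,6E)-farnesyl bromide
Product: 3 (2E,6E)-farnesyltributylstannane
Conditions: Bu3SnLi (from Bu3SnH + LDA), THF, –78 → 0 °C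
Reagents that add atoms: tributylstannyllithium, CCCC[Sn]([Li])(CCCC)CCCC
Why: SN2 displacement of the primary allylic bromide by the stannyl anion retains the E,E alkene geometry; no stereocentre is formed.

**Step 2**
Reactants: 1 (2-iodo-4-methoxyphenol), 3
Product: 4 (2-[(2E,6E)-farnesyl]-4-methoxyphenol)
Conditions: Pd(PPh3)4 (5 mol %), LiCl, DMF, 60 °C
Reagents that add atoms: none
Why: Stille coupling of the aryl iodide with the allylstannane gives the linear farnesyl arene, and the free phenol is tolerated.

**Step 3**
Reactants: 4
Product: 5 (2-farnesyl-4,4-dimethoxycyclohexa-2,5-dien-1-one)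
Conditions: PhI(OAc)2 (1.1 equiv), MeOH, 0 °C, 20 min
Reagents that add atoms: methanol, CO
Why: Hypervalent-iodine oxidative dearomatisation of a p-methoxyphenol gives the quinone monoketal; the former C–OMe carbon becomes the ketal and the former C–OH carbon becomes the ketone, and no stereocentre is formed.

**Step 4**
Reactants: 5
Product: 6 (racemic TMS dienol ether of the 5-ethyl conjugate adduct)
Conditions: EtMgBr (3 equiv), CuBr·SMe2 (20 mol %), TMSCl (3 equiv), THF, –78 °C, 1 h
Reagents that add atoms: ethylmagnesium bromide, CC[Mg]Br; chlorotrimethylsilane, C[Si](C)(C)Cl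
Why: Cu-catalysed, TMSCl-accelerated conjugate addition goes to the unsubstituted enone, which is more electrophilic than the α-farnesyl enone. The new C–H stereocentre is destroyed in step 5.

**Step 5**
Reactants: 6
Product: 7 (5-ethyl-2-farnesyl-4,4-dimethoxycyclohexa-2,5-dien-1-one)
Conditions: Pd(OAc)2 (1.1 equiv), MeCN, 25 °C, 12 h
Reagents that add atoms: none
Why: Saegusa–Ito oxidation of the silyl dienol ether restores the enone, now carrying the β-ethyl group, and gives an achiral, prochiral cross-conjugated dienone.

**Step 6**
Reactants: 7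
Product: 8 ((1R,6S)-4-ethyl-5,5-dimethoxy-1-farnesyl-7-oxabicyclo[4.1.0]hept-3-en-2-one)
Conditions: 9-amino-9-deoxy-epi-quinine·2 TFA (20 mol %), 30% aq. H2O2 (5 equiv), dioxane, 25 °C, 48 h
Reagents that add atoms: hydrogen peroxide, OO
Why: Proposed new method: this is a Weitz–Scheffer epoxidation by primary-amine iminium catalysis, closest to the known cinchona-amine/H2O2 epoxidation of 2-substituted cyclohexenones. The chiral iminium directs hydroperoxide addition to one enantiotopic face of the β-CH of the farnesyl-bearing enone, and ring closure of the resulting enamine onto the O–O bond sets both epoxide stereocentres. The β,β-disubstituted ethyl enone and the isolated farnesyl alkenes are not attacked, unlike with peracids.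

**Step 7**
Reactants: 8
Product: 9 ((1R,6S)-4-ethyl-1-farnesyl-7-oxabicyclo[4.1.0]hept-3-ene-2,5-dione)
Conditions: TFA (5 equiv), H2O/MeCN (1:9), 0 °C, 30 min
Reagents that add atoms: water, O
Why: Mild aqueous-acid hydrolysis of the dimethyl ketal; the epoxy ketone resists opening, and no stereocentre is touched.

**Step 8**
Reactants: 9
Product: 10 (target, (1R,5R,6R)-4-ethyl-5-hydroxy-1-[(2E,6E)-farnesyl]-7-oxabicyclo[4.1.0]hept-3-en-2-one)
Conditions: NaBH4 (1.0 equiv), CeCl3·7H2O (1.1 equiv), MeOH/CH2Cl2 (1:1), –78 °C, 30 min
Reagents that add atoms: none (hydride adds only H)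
Why: Luche reduction. C5 is less hindered than C2, which sits next to the quaternary farnesyl-bearing carbon, and is more electrophilic because the ethyl group is β to C2 and deactivates it. Hydride attacks anti to the epoxide oxygen, so the new C5–OH is cis to the epoxide, which matches the target.

## Compound list
1 | 2-iodo-4-methoxyphenol | Oc1ccc(OC)cc1I | starting material
2 | (2E,6E)-farnesyl bromide | BrC/C=C(\C)CC/C=C(\C)CCC=C(C)C | starting material
3 | (2E,6E)-farnesyltributylstannane | CCCC[Sn](CCCC)(CCCC)C/C=C(\C)CC/C=C(\C)CCC=C(C)C | intermediate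
4 | 2-farnesyl-4-methoxyphenol | COc1ccc(O)c(C/C=C(\C)CC/C=C(\C)CCC=C(C)C)c1 | intermediate
5 | 2-farnesyl-4,4-dimethoxycyclohexa-2,5-dien-1-one | COC1(OC)C=CC(=O)C(C/C=C(\C)CC/C=C(\C)CCC=C(C)C)=C1 | intermediate
6 | TMS dienol ether of the 5-ethyl conjugate adduct (racemic at C5) | CCC1C=C(O[Si](C)(C)C)C(C/C=C(\C)CC/C=C(\C)CCC=C(C)C)=CC1(OC)OC | intermediate
7 | 5-ethyl-2-farnesyl-4,4-dimethoxycyclohexa-2,5-dien-1-one | CCC1=CC(=O)C(C/C=C(\C)CC/C=C(\C)CCC=C(C)C)=CC1(OC)OC | intermediate
8 | (1R,6S)-epoxy ketal | CCC1=CC(=O)[C@]2(C/C=C(\C)CC/C=C(\C)CCC=C(C)C)O[C@@H]2C1(OC)OC | intermediate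
9 | (1R,6S)-epoxyquinone | CCC1=CC(=O)[C@]2(C/C=C(\C)CC/C=C(\C)CCC=C(C)C)O[C@@H]2C1=O | intermediate
10 | (1R,5R,6R) cis-epoxy alcohol | CCC1=CC(=O)[C@]2(C/C=C(\C)CC/C=C(\C)CCC=C(C)C)O[C@@H]2[C@@H]1O | target

## Totals
Total steps: 8, including the stannane preparation.
Longest linear sequence: 8 steps (2 → 3 → 4 → 5 → 6 → 7 → 8 → 9 → 10). The iodophenol branch (1 → 4) is shorter.

## Three steps most likely to fail
1. **Step 6 (enantioselective epoxidation of the hindered dienone ketal).** Iminium formation next to the α-farnesyl group, hydroperoxide addition next to C(OMe)2, or low ee are all possible.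
   Fallback: change the source of chirality. Epoxidise racemically (TBHP/Triton B) and resolve the epoxyquinone 9 by preparative chiral HPLC.
2. **Steps 4/5 (regioselective ethyl addition next to the ketal, then Saegusa).** The Grignard or TMSCl may ionise the ketal and aromatise it, Et may add at the wrong enone, or Pd(II) may attack the farnesyl alkenes.
   Fallback: install the ethyl group at the arene stage. Farnesylate 3-ethyl-4-methoxyphenol by ortho-lithiation of its MOM ether and Cu-catalysed alkylation with farnesyl bromide, remove the MOM group, then oxidise directly with PIDA/MeOH to give 7.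
3. **Step 8 (facial and chemoselectivity of the reduction).** Hydride may attack syn to the epoxide, giving the trans-epoxy alcohol, or may reduce C2.
   Fallback: accept the mixture, separate the trans-epoxy alcohol, and invert it to the cis isomer by Mitsunobu reaction (p-nitrobenzoic acid, DIAD, PPh3; then K2CO3/MeOH).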